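## Retrosynthetic overview

1. Feature: in ring C (O1–C2–C3–C4–C4a–C8a), the C3–C4 bond links C2, the ether carbon carrying ring B, to C4, the methine shared by rings A and D. Drawn as C3=C4, ring C splits by metathesis logic into a 1-arylallyl aryl ether and a 1,1-diarylethylene.
2. Target ⇒ pentabenzyl cis-flavan. Benzyl hydrogenolysis comes last; the dodecanoyl group enters ring D late by bromination, Br/Li exchange, addition to dodecanal and oxidation.
3. cis-Flavan ⇒ (2R)-2,4-diaryl-2H-chromene. Hydrogenation anti to ring B relays C2 to C4.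
4. Chromene ⇒ diene by ring-closing metathesis. Ring C is the only ring formed; rings A, B and D are bought. Diene ⇒ 2-(1-arylvinyl)phenol + 4-benzyloxycinnamyl methyl carbonate by iridium-catalysed asymmetric allylic etherification, which sets C2.
5. Phenol ⇒ ring D aryllithium + O-allyl-protected 4-benzyloxysalicylaldehyde, then oxidation, MeLi addition/dehydration and deallylation.

Key step: step 11

Assumption: the (Ra,Rc,Rc) antipode of the phosphoramidite is taken to deliver the (R)-allyl aryl ether. The sense is to be verified on that ether, and the mirror-image ligand would be used otherwise with no other change.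

## Route

Step 1
Reactants: 1 1,3,5-tribenzyloxybenzene
Product: 2 2-bromo-1,3,5-tribenzyloxybenzene
Conditions: NBS (1.0 equiv), CH2Cl2, −40 → 0 °C, dark
Reagents that add atoms: N-bromosuccinimide, O=C1CCC(=O)N1Br
Why: Electrophilic aromatic bromination of a phloroglucinol triether is fast in the cold, the three free positions are equivalent and the first bromine deactivates the ring, so one equivalent should stop at the monobromide.

Step 2
Reactants: 3 4-benzyloxy-2-hydroxybenzaldehyde
Product: 4 2-allyloxy-4-benzyloxybenzaldehyde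
Conditions: allyl bromide (1.2 equiv), K2CO3 (1.5 equiv), DMF, 50 °C
Reagents that add atoms: allyl bromide, C=CCBr
Why: Williamson etherification of the only phenol masks the acidic OH for the organolithium steps with a group that can later be removed under neutral conditions in the presence of benzyl ethers.

Step 3
Reactants: 2 2-bromo-1,3,5-tribenzyloxybenzene; 4 2-allyloxy-4-benzyloxybenzaldehyde
Product: 6 (2-allyloxy-4-benzyloxyphenyl)(2,4,6-tribenzyloxyphenyl)methanol (racemic), via aryllithium 5 (not isolated)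
Conditions: 2, n-BuLi (1.05 equiv), THF, −78 °C; then 4, −78 → −20 °C; H2O
Reagents that add atoms: none
Why: Bromine–lithium exchange outruns benzylic deprotonation at −78 °C, and 1,2-addition of the aryllithium to the non-enolisable aldehyde gives the carbinol, whose racemic centre is erased in the next step.

Step 4
Reactants: 6 (2-allyloxy-4-benzyloxyphenyl)(2,4,6-tribenzyloxyphenyl)methanol
Product: 7 (2-allyloxy-4-benzyloxyphenyl)(2,4,6-tribenzyloxyphenyl)methanone
Conditions: activated MnO2 (15 equiv), CH2Cl2, rt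
Reagents that add atoms: none
Why: MnO2 oxidation of a doubly benzylic, electron-rich alcohol runs under neutral conditions, which avoids ionisation of the acid-labile benzhydrol and leaves the allyl and benzyl ethers untouched.

Step 5
Reactants: 7 (2-allyloxy-4-benzyloxyphenyl)(2,4,6-tribenzyloxyphenyl)methanone
Product: 9 2-allyloxy-4-benzyloxy-1-[1-(2,4,6-tribenzyloxyphenyl)vinyl]benzene, via tertiary carbinol 8 (not isolated)
Conditions: MeLi (2 equiv), THF, −78 → 0 °C; H2O; crude carbinol, PPTS (5 mol%), CH2Cl2, rt; Et3N quench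
Reagents that add atoms: methyllithium, [Li]C
Why: 1,2-Addition of small methyllithium tolerates the three ortho alkoxy groups that would slow a bulky phosphorus ylide, and the 1,1-diarylethanol then undergoes E1 dehydration with trace acid because both alkoxyaryl rings stabilise its cation.

Step 6
Reactants: 9 2-allyloxy-4-benzyloxy-1-[1-(2,4,6-tribenzyloxyphenyl)vinyl]benzene
Product: 10 5-benzyloxy-2-[1-(2,4,6-tribenzyloxyphenyl)vinyl]phenol
Conditions: Pd(PPh3)4 (5 mol%), morpholine (5 equiv), THF, rt
Reagents that add atoms: none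
Why: In this Tsuji–Trost deallylation zerovalent palladium ionises only the allyl aryl ether and morpholine traps the π-allyl fragment, so the phenol is freed under neutral conditions that spare the acid-sensitive 1,1-diarylethylene and the benzyl ethers.

Step 7
Reactants: 11 4-benzyloxybenzaldehyde
Product: 12 methyl (E)-3-(4-benzyloxyphenyl)acrylate
Conditions: Ph3P=CHCO2Me (1.1 equiv), toluene, 80 °C
Reagents that add atoms: methyl (triphenylphosphoranylidene)acetate, COC(=O)C=P(c1ccccc1)(c1ccccc1)c1ccccc1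
Why: The Wittig reaction of a stabilised ylide with an aromatic aldehyde should give the E-cinnamate, the alkene geometry that the later iridium catalysis requires.

Step 8
Reactants: 12 methyl (E)-3-(4-benzyloxyphenyl)acrylate
Product: 13 (E)-3-(4-benzyloxyphenyl)prop-2-en-1-ol
Conditions: i-Bu2AlH (2.2 equiv), CH2Cl2, −78 °C; aqueous work-up
Reagents that add atoms: none
Why: 1,2-Reduction of an enoate with i-Bu2AlH gives the allylic alcohol without touching the alkene or the benzyl ether.

Step 9
Reactants: 13 (E)-3-(4-benzyloxyphenyl)prop-2-en-1-ol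
Product: 14 (E)-3-(4-benzyloxyphenyl)allyl methyl carbonate
Conditions: ClCO2Me (1.3 equiv), pyridine (2 equiv), CH2Cl2, 0 °C
Reagents that add atoms: methyl chloroformate, COC(=O)Cl
Why: O-Acylation of the primary alcohol under basic conditions installs the leaving group while avoiding ionisation of the electron-rich cinnamyl system.

Step 10
Reactants: 10 5-benzyloxy-2-[1-(2,4,6-tribenzyloxyphenyl)vinyl]phenol; 14 (E)-3-(4-benzyloxyphenyl)allyl methyl carbonate
Product: 15 (R)-4-benzyloxy-2-{[1-(4-benzyloxyphenyl)prop-2-en-1-yl]oxy}-1-[1-(2,4,6-tribenzyloxyphenyl)vinyl]benzene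
Conditions: [Ir(cod)Cl]2 (2 mol%), (Ra,Rc,Rc)-O,O'-(1,1'-binaphthyl-2,2'-diyl) N,N-bis(1-phenylethyl)phosphoramidite (4 mol%), 1,5,7-triazabicyclo[4.4.0]dec-5-ene (8 mol%), THF, rt (activation); then 10, 14 (1.3 equiv), THF, rt → 35 °C
Reagents that add atoms: none
Why: In this iridium-catalysed asymmetric allylic etherification the cyclometalated iridium–phosphoramidite complex ionises the linear carbonate, the released methoxide deprotonates 10, and the phenoxide attacks the aryl-bearing allyl terminus anti to the metal, so the branched ether forms and the ligand fixes C2 as R.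

Step 11
Reactants: 15 (R)-4-benzyloxy-2-{[1-(4-benzyloxyphenyl)prop-2-en-1-yl]oxy}-1-[1-(2,4,6-tribenzyloxyphenyl)vinyl]benzene
Product: 16 (2R)-7-benzyloxy-2-(4-benzyloxyphenyl)-4-(2,4,6-tribenzyloxyphenyl)-2H-chromene
Conditions: second-generation Grubbs catalyst RuCl2(=CHPh)(PCy3)(H2IMes) (2 × 5 mol%), 1,4-benzoquinone (10 mol%), toluene (0.005 M), 70 °C, Ar sparge, dark
Reagents that add atoms: none
Why: In this ring-closing olefin metathesis the ruthenium benzylidene first exchanges with the accessible monosubstituted vinyl group, the resulting alkylidene (future C3) undergoes intramolecular [2+2] cycloaddition with the 1,1-diarylethylene so that ruthenium sits on the CH2 terminus and C3 bonds to the diaryl carbon (future C4), and cycloreversion releases 16 and Ru=CH2, which expels ethene on reloading. The closest known reaction type is the closure of 2-(1-arylvinyl)phenyl allyl ethers to 4-aryl-2H-chromenes with this catalyst. Ring C closes as a six-membered ring from an octa-1,7-diene-type array in which O1, C8a, C4a and C4 are already held on ring A, which, with high dilution and ethene removal, favours cyclisation over oligomerisation. No stereocentre is created, and C2, next to the reacting vinyl group, keeps its R configuration as long as no ruthenium hydride migrates the double bond and the chromene does not ring-open electrocyclically, hence the benzoquinone, the 70 °C ceiling and the exclusion of light. The required chemoselectivity comes from the substrate, since a 1,1-diarylethylene neither initiates nor homodimerises and can only accept the tethered alkylidene. The cost is the shielding of that alkene by the two ortho benzyloxy groups of ring D, so a high loading added in portions is planned.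

Step 12
Reactants: 16 (2R)-7-benzyloxy-2-(4-benzyloxyphenyl)-4-(2,4,6-tribenzyloxyphenyl)-2H-chromene
Product: 17 (2R,4R)-7-benzyloxy-2-(4-benzyloxyphenyl)-4-(2,4,6-tribenzyloxyphenyl)chroman (2,4-cis)
Conditions: [Ir(cod)(PCy3)(py)]PF6 (2 × 5 mol%), H2 (50 bar), CH2Cl2, rt, dark
Reagents that add atoms: none
Why: This homogeneous hydrogenation uses a cationic iridium catalyst that accepts trisubstituted alkenes and does not hydrogenolyse benzyl ethers, and syn delivery of H2 to the face opposite ring B places H-4 trans and ring D cis to ring B, setting C4 as R by substrate control.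

Step 13
Reactants: 17 (2R,4R)-7-benzyloxy-2-(4-benzyloxyphenyl)-4-(2,4,6-tribenzyloxyphenyl)chroman
Product: 18 (2R,4R)-7-benzyloxy-2-(4-benzyloxyphenyl)-4-(3-bromo-2,4,6-tribenzyloxyphenyl)chroman
Conditions: NBS (1.0 equiv), CH2Cl2, −78 → −20 °C, dark
Reagents that add atoms: N-bromosuccinimide, O=C1CCC(=O)N1Br
Why: Electrophilic aromatic bromination should go to ring D, the only ring activated by three alkoxy groups, whose two free positions are equivalent by rotation about the C4–aryl bond, and the cold neutral medium leaves C2 and C4 undisturbed.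

Step 14
Reactants: 18 (2R,4R)-7-benzyloxy-2-(4-benzyloxyphenyl)-4-(3-bromo-2,4,6-tribenzyloxyphenyl)chroman; 19 dodecanal
Product: 21 1-{2,4,6-tribenzyloxy-3-[(2R,4R)-7-benzyloxy-2-(4-benzyloxyphenyl)chroman-4-yl]phenyl}dodecan-1-ol (carbinol epimers), via aryllithium 20 (not isolated)
Conditions: 18, n-BuLi (1.1 equiv), THF, −78 °C; then 19 (1.5 equiv), −78 → −40 °C; H2O
Reagents that add atoms: none
Why: Bromine–lithium exchange followed by 1,2-addition to the aldehyde attaches the C12 chain without any acid that could ionise the C2–O bond, and the new carbinol centre, formed without control, is removed by the next oxidation.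

Step 15
Reactants: 21 1-{2,4,6-tribenzyloxy-3-[(2R,4R)-7-benzyloxy-2-(4-benzyloxyphenyl)chroman-4-yl]phenyl}dodecan-1-ol
Product: 22 1-{2,4,6-tribenzyloxy-3-[(2R,4R)-7-benzyloxy-2-(4-benzyloxyphenyl)chroman-4-yl]phenyl}dodecan-1-one
Conditions: (n-Pr4N)RuO4 (5 mol%), N-methylmorpholine N-oxide (1.5 equiv), 4 Å MS, CH2Cl2, rt
Reagents that add atoms: none
Why: The Ley–Griffith oxidation converts the secondary benzylic alcohol into the aryl ketone under neutral conditions, so the easily ionised trialkoxybenzylic alcohol does not eliminate and the ethers and both ring stereocentres are unaffected.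

Step 16
Reactants: 22 1-{2,4,6-tribenzyloxy-3-[(2R,4R)-7-benzyloxy-2-(4-benzyloxyphenyl)chroman-4-yl]phenyl}dodecan-1-one
Product: 23 1-{2,4,6-trihydroxy-3-[(2R,4R)-7-hydroxy-2-(4-hydroxyphenyl)chroman-4-yl]phenyl}dodecan-1-one (CNP0293819.1)
Conditions: H2 (1 atm), Pd/C (10 wt% Pd), EtOAc–MeOH 1:1, rt, stopped at full debenzylation
Reagents that add atoms: none
Why: Catalytic hydrogenolysis cleaves the five aryl benzyl ethers much faster than the cyclic C2–O bond or the hindered, then hydrogen-bonded, aryl ketone reacts at 1 atm in neutral solvent, so C2 and C4 are retained.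

## Compound list

1 | 1,3,5-tribenzyloxybenzene | c1ccc(COc2cc(OCc3ccccc3)cc(OCc3ccccc3)c2)cc1 | starting material
2 | 2-bromo-1,3,5-tribenzyloxybenzene | Brc1c(OCc2ccccc2)cc(OCc2ccccc2)cc1OCc1ccccc1 | intermediate
3 | 4-benzyloxy-2-hydroxybenzaldehyde | O=Cc1ccc(OCc2ccccc2)cc1O | starting material
4 | 2-allyloxy-4-benzyloxybenzaldehyde | C=CCOc1cc(OCc2ccccc2)ccc1C=O | intermediate
5 | 2,4,6-tribenzyloxyphenyllithium | [Li]c1c(OCc2ccccc2)cc(OCc2ccccc2)cc1OCc1ccccc1 | intermediate
6 | (2-allyloxy-4-benzyloxyphenyl)(2,4,6-tribenzyloxyphenyl)methanol, racemic | C=CCOc1cc(OCc2ccccc2)ccc1C(O)c1c(OCc2ccccc2)cc(OCc2ccccc2)cc1OCc1ccccc1 | intermediate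
7 | (2-allyloxy-4-benzyloxyphenyl)(2,4,6-tribenzyloxyphenyl)methanone | C=CCOc1cc(OCc2ccccc2)ccc1C(=O)c1c(OCc2ccccc2)cc(OCc2ccccc2)cc1OCc1ccccc1 | intermediate
8 | 1-(2-allyloxy-4-benzyloxyphenyl)-1-(2,4,6-tribenzyloxyphenyl)ethanol, racemic | C=CCOc1cc(OCc2ccccc2)ccc1C(C)(O)c1c(OCc2ccccc2)cc(OCc2ccccc2)cc1OCc1ccccc1 | intermediate
9 | 2-allyloxy-4-benzyloxy-1-[1-(2,4,6-tribenzyloxyphenyl)vinyl]benzene | C=CCOc1cc(OCc2ccccc2)ccc1C(=C)c1c(OCc2ccccc2)cc(OCc2ccccc2)cc1OCc1ccccc1 | intermediate
10 | 5-benzyloxy-2-[1-(2,4,6-tribenzyloxyphenyl)vinyl]phenol | C=C(c1ccc(OCc2ccccc2)cc1O)c1c(OCc2ccccc2)cc(OCc2ccccc2)cc1OCc1ccccc1 | intermediate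
11 | 4-benzyloxybenzaldehyde | O=Cc1ccc(OCc2ccccc2)cc1 | starting material
12 | methyl (E)-3-(4-benzyloxyphenyl)acrylate | COC(=O)/C=C/c1ccc(OCc2ccccc2)cc1 | intermediate
13 | (E)-3-(4-benzyloxyphenyl)prop-2-en-1-ol | OC/C=C/c1ccc(OCc2ccccc2)cc1 | intermediate
14 | (E)-3-(4-benzyloxyphenyl)allyl methyl carbonate | COC(=O)OC/C=C/c1ccc(OCc2ccccc2)cc1 | intermediate
15 | (R)-4-benzyloxy-2-{[1-(4-benzyloxyphenyl)prop-2-en-1-yl]oxy}-1-[1-(2,4,6-tribenzyloxyphenyl)vinyl]benzene | C=C[C@@H](Oc1cc(OCc2ccccc2)ccc1C(=C)c1c(OCc2ccccc2)cc(OCc2ccccc2)cc1OCc1ccccc1)c1ccc(OCc2ccccc2)cc1 | intermediate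
16 | (2R)-7-benzyloxy-2-(4-benzyloxyphenyl)-4-(2,4,6-tribenzyloxyphenyl)-2H-chromene | c1ccc(COc2cc(OCc3ccccc3)c(C3=C[C@H](c4ccc(OCc5ccccc5)cc4)Oc4cc(OCc5ccccc5)ccc43)c(OCc3ccccc3)c2)cc1 | intermediate
17 | (2R,4R)-7-benzyloxy-2-(4-benzyloxyphenyl)-4-(2,4,6-tribenzyloxyphenyl)chroman | c1ccc(COc2cc(OCc3ccccc3)c([C@@H]3C[C@H](c4ccc(OCc5ccccc5)cc4)Oc4cc(OCc5ccccc5)ccc43)c(OCc3ccccc3)c2)cc1 | intermediate
18 | (2R,4R)-7-benzyloxy-2-(4-benzyloxyphenyl)-4-(3-bromo-2,4,6-tribenzyloxyphenyl)chroman | Brc1c(OCc2ccccc2)cc(OCc2ccccc2)c([C@@H]2C[C@H](c3ccc(OCc4ccccc4)cc3)Oc3cc(OCc4ccccc4)ccc32)c1OCc1ccccc1 | intermediate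
19 | dodecanal | CCCCCCCCCCCC=O | starting material
20 | 2,4,6-tribenzyloxy-3-[(2R,4R)-7-benzyloxy-2-(4-benzyloxyphenyl)chroman-4-yl]phenyllithium | [Li]c1c(OCc2ccccc2)cc(OCc2ccccc2)c([C@@H]2C[C@H](c3ccc(OCc4ccccc4)cc3)Oc3cc(OCc4ccccc4)ccc32)c1OCc1ccccc1 | intermediate
21 | 1-{2,4,6-tribenzyloxy-3-[(2R,4R)-7-benzyloxy-2-(4-benzyloxyphenyl)chroman-4-yl]phenyl}dodecan-1-ol, carbinol epimers | CCCCCCCCCCCC(O)c1c(OCc2ccccc2)cc(OCc2ccccc2)c([C@@H]2C[C@H](c3ccc(OCc4ccccc4)cc3)Oc3cc(OCc4ccccc4)ccc32)c1OCc1ccccc1 | intermediate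
22 | 1-{2,4,6-tribenzyloxy-3-[(2R,4R)-7-benzyloxy-2-(4-benzyloxyphenyl)chroman-4-yl]phenyl}dodecan-1-one | CCCCCCCCCCCC(=O)c1c(OCc2ccccc2)cc(OCc2ccccc2)c([C@@H]2C[C@H](c3ccc(OCc4ccccc4)cc3)Oc3cc(OCc4ccccc4)ccc32)c1OCc1ccccc1 | intermediate
23 | 1-{2,4,6-trihydroxy-3-[(2R,4R)-7-hydroxy-2-(4-hydroxyphenyl)chroman-4-yl]phenyl}dodecan-1-one | CCCCCCCCCCCC(=O)c1c(O)cc(O)c([C@@H]2C[C@H](c3ccc(O)cc3)Oc3cc(O)ccc32)c1O | target

## Step count and risks

Total step count: 16.
Longest linear sequence: 12 (steps 1, 3, 4, 5, 6, 10, 11, 12, 13, 14, 15, 16). Steps 2 and 7–9 run in parallel.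

**Step 11 (ring-closing metathesis).**
- What may go wrong:
  - The tethered alkylidene may fail to engage the alkene, which is flanked on both faces by the ortho benzyloxy groups of ring D, so the closure stalls.
  - While it stalls, catalyst decay to hydrides could start double-bond migration in the allyl ether.
  - Long heating or light could erode C2 through reversible electrocyclic opening of the chromene.
- Fallback (sets out from 2, comes back at 16): the C4–ring D bond is made by carbonyl addition instead of being carried through the metathesis. Commercial 7-hydroxychromone would be benzylated (BnBr, K2CO3, DMF) to 7-benzyloxy-4H-chromen-4-one F1. Asymmetric conjugate addition of 4-benzyloxyphenylboronic acid would follow (Pd(OCOCF3)2, the t-BuPyOx antipode chosen for R, NH4PF6, H2O, ClCH2CH2Cl, 60 °C), giving (2R)-7-benzyloxy-2-(4-benzyloxyphenyl)chroman-4-one F2. Aryllithium 5, generated from 2 as in step 3, would add to the ketone at −78 °C to give (2R)-7-benzyloxy-2-(4-benzyloxyphenyl)-4-(2,4,6-tribenzyloxyphenyl)chroman-4-ol F3. Mild dehydration (MsCl/Et3N or PPTS) towards C3 would then deliver 16.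

**Step 10 (allylic etherification).**
- What may go wrong:
  - The phenoxide, crowded by the ortho 1-arylvinyl group, may attack slowly.
  - Slow attack would leave time for branched-to-linear isomerisation and loss of enantiopurity by re-ionisation of the electron-rich allyl ether.
- Fallback (sets out from 3, 14 and 2, comes back at 15): the order of bond formation is reversed so that the unhindered phenol is the nucleophile. Aldehyde 3 and carbonate 14 would be coupled with the same iridium catalyst to (R)-4-benzyloxy-2-{[1-(4-benzyloxyphenyl)prop-2-en-1-yl]oxy}benzaldehyde F4. Aryllithium 5 (from 2) would add at −78 °C to give the diaryl carbinol F5, and MnO2 would give the diaryl ketone F6. MeLi at −78 °C would give the 1,1-diarylethanol F7, and PPTS-catalysed dehydration would give 15. No phenol protecting group is then needed.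

**Step 12 (hydrogenation).**
- What may go wrong:
  - The shielded trisubstituted alkene may not bind to iridium.
  - Facial selectivity may be poor if ring B sits pseudo-equatorial.
  - Acidic iridium hydrides could ionise the allylic C2–O bond.
- Fallback (sets out from 16, comes back at 17): the shielding benzyl groups are removed while the alkene is saturated on a metal surface. H2 (1 atm) over Pd/C in EtOAc–EtOH would cleave the benzyl ethers. The now less crowded flav-3-ene would adsorb on the face away from ring B and be reduced to (2R,4R)-2-(4-hydroxyphenyl)-4-(2,4,6-trihydroxyphenyl)chroman-7-ol F8. Per-O-benzylation (BnBr, K2CO3, DMF, rt) would return to 17.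

Further compounds
F1 | step 11 | 7-benzyloxy-4H-chromen-4-one | O=c1ccoc2cc(OCc3ccccc3)ccc12
F2 | step 11 | (2R)-7-benzyloxy-2-(4-benzyloxyphenyl)chroman-4-one | O=C1C[C@H](c2ccc(OCc3ccccc3)cc2)Oc2cc(OCc3ccccc3)ccc21
F3 | step 11 | (2R)-7-benzyloxy-2-(4-benzyloxyphenyl)-4-(2,4,6-tribenzyloxyphenyl)chroman-4-ol, C4 epimers | OC1(c2c(OCc3ccccc3)cc(OCc3ccccc3)cc2OCc2ccccc2)C[C@H](c2ccc(OCc3ccccc3)cc2)Oc2cc(OCc3ccccc3)ccc21
F4 | step 10 | (R)-4-benzyloxy-2-{[1-(4-benzyloxyphenyl)prop-2-en-1-yl]oxy}benzaldehyde | C=C[C@@H](Oc1cc(OCc2ccccc2)ccc1C=O)c1ccc(OCc2ccccc2)cc1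
F5 | step 10 | (4-benzyloxy-2-{[(R)-1-(4-benzyloxyphenyl)prop-2-en-1-yl]oxy}phenyl)(2,4,6-tribenzyloxyphenyl)methanol, carbinol epimers | C=C[C@@H](Oc1cc(OCc2ccccc2)ccc1C(O)c1c(OCc2ccccc2)cc(OCc2ccccc2)cc1OCc1ccccc1)c1ccc(OCc2ccccc2)cc1
F6 | step 10 | (4-benzyloxy-2-{[(R)-1-(4-benzyloxyphenyl)prop-2-en-1-yl]oxy}phenyl)(2,4,6-tribenzyloxyphenyl)methanone | C=C[C@@H](Oc1cc(OCc2ccccc2)ccc1C(=O)c1c(OCc2ccccc2)cc(OCc2ccccc2)cc1OCc1ccccc1)c1ccc(OCc2ccccc2)cc1
F7 | step 10 | 1-(4-benzyloxy-2-{[(R)-1-(4-benzyloxyphenyl)prop-2-en-1-yl]oxy}phenyl)-1-(2,4,6-tribenzyloxyphenyl)ethanol, carbinol epimers | C=C[C@@H](Oc1cc(OCc2ccccc2)ccc1C(C)(O)c1c(OCc2ccccc2)cc(OCc2ccccc2)cc1OCc1ccccc1)c1ccc(OCc2ccccc2)cc1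
F8 | step 12 | (2R,4R)-2-(4-hydroxyphenyl)-4-(2,4,6-trihydroxyphenyl)chroman-7-ol | Oc1cc(O)c([C@@H]2C[C@H](c3ccc(O)cc3)Oc3cc(O)ccc32)c(O)c1
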